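**Strategy.** The target is the (S)-configured tiglate of alkannin. Everything rests on opening quinone ring B at C1–C2 and C3–C4: carbonyls C1 and C4 sit on C8a and C4a of ring A and form a phthaloyl unit, while C2–C3, with the side chain on C2 and hydrogen on C3, is a terminal alkyne. In one operation a phthaloylcobalt metallacycle, generated by C–C activation of 3,6-bis(methoxymethoxy)benzocyclobutene-1,2-dione, inserts that alkyne and closes ring B directly as the quinone. The alkyne is the (S)-propargylic alcohol already acylated with tiglic acid, so that after the annulation only the two MOM ethers remain to be cleaved.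

Key step: step 8

Remark on the structures: C1' of the target carries O, quinone carbon C2, C2'H2 and H and is (S) as drawn (alkannin series). The priority order O > alkynyl or quinonyl carbon > CH2 > H holds throughout, so the propargylic alcohol, its tiglate, the protected quinone and the target all carry the descriptor (S). No structure needed correction.

Remark on the design: the side-chain oxygen goes through the annulation as the tiglate itself, not as a silyl ether. This keeps fluoride, DMAP and acylation chemistry away from the base- and nucleophile-sensitive quinone. The phenols are MOM ethers because these survive the amide base of the aryne step and can be removed at the end by chelation to the peri carbonyls.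

Assumption: 2-bromobenzene-1,4-diol, 1,1-dimethoxyethene, 4-methylpent-3-enoic acid, ethynyltrimethylsilane, tiglic acid, ClCo(PPh3)3 and Ru[(S,S)-TsDPEN](p-cymene) are purchased.

**Route**

Step 1
Reactants: 1 2-bromobenzene-1,4-diol (bromohydroquinone)
Product: 2 2-bromo-1,4-bis(methoxymethoxy)benzene
Conditions: MOMCl (2.6 equiv), iPr2NEt (3.5 equiv), CH2Cl2, 0 °C → rt
Reagents that add atoms: chloromethyl methyl ether, COCCl
Why: Both phenols are O-alkylated by the reactive α-chloro ether under amine base (MOM protection), giving acetal ethers that tolerate NaNH2 and the later organometallic steps.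

Step 2
Reactants: 2 2-bromo-1,4-bis(methoxymethoxy)benzene; 3 1,1-dimethoxyethene
Product: 6 3,6-bis(methoxymethoxy)benzocyclobutenone, via aryne 4 (not isolated), via dimethyl ketal 5 (not isolated)
Conditions: NaNH2 (4 equiv), 3 (3 equiv), THF, 65 °C; then 1 M aq. HCl, THF, 0 °C → rt
Reagents that add atoms: water, O
Why: Deprotonation between Br and OMOM and loss of bromide give the symmetrical aryne, which undergoes (2+2) cycloaddition with the electron-rich ketene acetal to a single ketal, and this ketone ketal is hydrolysed by dilute acid far faster than the formaldehyde-derived aryl MOM acetals.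

Step 3
Reactants: 6 3,6-bis(methoxymethoxy)benzocyclobutenone
Product: 8 3,6-bis(methoxymethoxy)benzocyclobutene-1,2-dione, via gem-dibromide 7 (not isolated)
Conditions: NBS (2.2 equiv), AIBN (cat.), PhCF3, 85 °C; filter, evaporate; then Ag2CO3, MeCN–H2O, rt
Reagents that add atoms: water, O
Why: Wohl–Ziegler radical bromination occurs twice at the only benzylic CH2, a position that enolisation chemistry cannot reach in this ring, and silver-assisted hydrolysis of the gem-dibromide under nearly neutral conditions then unmasks the second carbonyl without touching the MOM ethers.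

Step 4
Reactants: 9 4-methylpent-3-enoic acid
Product: 11 N-methoxy-N,4-dimethylpent-3-enamide, via acyl imidazolide 10 (not isolated)
Conditions: CDI (1.1 equiv), CH2Cl2, rt; then MeNH(OMe)·HCl (1.2 equiv), rt
Reagents that add atoms: N,O-dimethylhydroxylamine hydrochloride, CNOC.Cl
Why: Activation as the acyl imidazolide followed by aminolysis (Weinreb amide formation) needs no base stronger than imidazole, so the β,γ-double bond is not moved into conjugation.

Step 5
Reactants: 11 N-methoxy-N,4-dimethylpent-3-enamide; 12 ethynyltrimethylsilane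
Product: 13 6-methyl-1-(trimethylsilyl)hept-5-en-1-yn-3-one
Conditions: 12 (1.3 equiv), n-BuLi (1.25 equiv), THF, −78 °C; then 11, −78 → −20 °C; cold aq. NH4Cl
Reagents that add atoms: none
Why: In this Weinreb ketone synthesis the lithium acetylide adds once to give a chelated tetrahedral intermediate that collapses to the ynone only on the cold, weakly acidic quench, which prevents over-addition and base-induced conjugation of the skipped enone.

Step 6
Reactants: 13 6-methyl-1-(trimethylsilyl)hept-5-en-1-yn-3-one
Product: 15 (S)-6-methylhept-5-en-1-yn-3-ol, via silylated (S)-alkynol 14 (not isolated)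
Conditions: Ru[(S,S)-TsDPEN](p-cymene) (1 mol%), iPrOH, rt; evaporate; then K2CO3 (0.3 equiv), MeOH, 0 °C → rt
Reagents that add atoms: none
Why: Noyori asymmetric transfer hydrogenation with the base-free amido complex of divalent ruthenium delivers hydride and proton through a six-membered transition state in which the alkynyl group, not the alkyl chain, lies next to the arene ligand, so the (S,S)-diamine sets the (S)-carbinol, and methanolysis then removes the alkynyl silyl group.

Step 7
Reactants: 15 (S)-6-methylhept-5-en-1-yn-3-ol; 16 tiglic acid ((E)-2-methylbut-2-enoic acid)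
Product: 17 (S)-6-methylhept-5-en-1-yn-3-yl (E)-2-methylbut-2-enoate
Conditions: 16 (1.3 equiv), DCC (1.4 equiv), DMAP (0.2 equiv), CH2Cl2, 0 °C → rt
Reagents that add atoms: none
Why: Steglich esterification acylates the secondary alcohol through the acylpyridinium ion without breaking the C–O bond of the stereocentre, so the (S) configuration and the stable (E) geometry of the acid are carried over.

Step 8
Reactants: 8 3,6-bis(methoxymethoxy)benzocyclobutene-1,2-dione; 17 (S)-6-methylhept-5-en-1-yn-3-yl (E)-2-methylbut-2-enoate
Product: 20 (S)-1-[5,8-bis(methoxymethoxy)-1,4-dioxo-1,4-dihydronaphthalen-2-yl]-4-methylpent-3-enyl (E)-2-methylbut-2-enoate, via bis(triphenylphosphine) phthaloylcobalt chloride 18 (not isolated), via dimethylglyoxime pyridine phthaloylcobalt chloride 19 (not isolated)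
Conditions: ClCo(PPh3)3 (1.05 equiv), PhCl, rt; then dimethylglyoxime (1.1 equiv), pyridine, rt; evaporate; then 17 (1.3 equiv), CoCl2·6H2O (2 equiv), MeCN, rt → 70 °C
Reagents that add atoms: none
Why: Monovalent cobalt adds oxidatively into the strained bond between the two carbonyl carbons of 8 to give the five-membered diacyl metallacycle 18 of trivalent cobalt, and exchange of the phosphines for dimethylglyoxime and pyridine gives octahedral 19, from which the Lewis acid CoCl2·6H2O opens a coordination site. The alkyne of 17 coordinates and inserts into one cobalt–acyl bond, forming C1–C2 of the quinone, and reductive elimination from the seven-membered cobaltacycle forms C3–C4, so ring B is closed by a metal-mediated (4+2) annulation of the four-atom phthaloyl unit with the two alkyne carbons, directly at the quinone oxidation level. The closest known reaction type is the naphthoquinone synthesis from phthaloylcobalt complexes of benzocyclobutenediones and alkynes. No stereocentre is formed, and C1', set in step 6, is a spectator under these neutral conditions. Regiochemistry needs no control because the phthaloyl unit is symmetric (MOM ethers at both C5 and C8), so either sense of insertion gives 20; the terminal alkyne is expected to react in preference to the trisubstituted prenyl and tiglate alkenes because it binds cobalt far better, and the chelating dioxime leaves room for only one alkyne, which suppresses double insertion.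

Step 9
Reactants: 20 (S)-1-[5,8-bis(methoxymethoxy)-1,4-dioxo-1,4-dihydronaphthalen-2-yl]-4-methylpent-3-enyl (E)-2-methylbut-2-enoate
Product: 21 (S)-1-(5,8-dihydroxy-1,4-dioxo-1,4-dihydronaphthalen-2-yl)-4-methylpent-3-enyl (E)-2-methylbut-2-enoate (O-tigloylalkannin, CNP0373203.1)
Conditions: MgBr2·OEt2 (6 equiv), CH2Cl2–Et2O, 0 °C → rt; then H2O/aq. NH4Cl
Reagents that add atoms: none
Why: Each MOM oxygen lies peri to a quinone carbonyl (O5 next to C4=O, O8 next to C1=O), so magnesium chelates both and bromide cleaves the activated acetal (Lewis acid cleavage of MOM ethers) in an aprotic medium in which the tiglate, the two alkenes and the C1' stereocentre are not engaged.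

**Compound list**

1 | 2-bromobenzene-1,4-diol (bromohydroquinone) | Oc1ccc(O)c(Br)c1 | starting material
2 | 2-bromo-1,4-bis(methoxymethoxy)benzene | COCOc1ccc(OCOC)c(Br)c1 | intermediate
3 | 1,1-dimethoxyethene | C=C(OC)OC | starting material
4 | 3,6-bis(methoxymethoxy)benzyne (formed in the flask) | COCOC1=CC=C(OCOC)C#C1 | intermediate
5 | 1,1-dimethoxy-3,6-bis(methoxymethoxy)-1,2-dihydrobenzocyclobutene (formed in the flask) | COCOc1ccc(OCOC)c2c1CC2(OC)OC | intermediate
6 | 3,6-bis(methoxymethoxy)benzocyclobutenone | COCOc1ccc(OCOC)c2c1CC2=O | intermediate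
7 | 2,2-dibromo-3,6-bis(methoxymethoxy)benzocyclobutenone (formed in the flask) | COCOc1ccc(OCOC)c2c1C(Br)(Br)C2=O | intermediate
8 | 3,6-bis(methoxymethoxy)benzocyclobutene-1,2-dione | COCOc1ccc(OCOC)c2C(=O)C(=O)c12 | intermediate
9 | 4-methylpent-3-enoic acid | CC(C)=CCC(=O)O | starting material
10 | 1-(4-methylpent-3-enoyl)imidazole (formed in the flask) | CC(C)=CCC(=O)n1ccnc1 | intermediate
11 | N-methoxy-N,4-dimethylpent-3-enamide | CC(C)=CCC(=O)N(C)OC | intermediate
12 | ethynyltrimethylsilane | C#C[Si](C)(C)C | starting material
13 | 6-methyl-1-(trimethylsilyl)hept-5-en-1-yn-3-one | CC(C)=CCC(=O)C#C[Si](C)(C)C | intermediate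
14 | (S)-6-methyl-1-(trimethylsilyl)hept-5-en-1-yn-3-ol (formed in the flask) | O[C@@H](CC=C(C)C)C#C[Si](C)(C)C | intermediate
15 | (S)-6-methylhept-5-en-1-yn-3-ol | O[C@@H](CC=C(C)C)C#C | intermediate
16 | tiglic acid, (E)-2-methylbut-2-enoic acid | C/C=C(\C)C(=O)O | starting material
17 | (S)-6-methylhept-5-en-1-yn-3-yl (E)-2-methylbut-2-enoate | C/C=C(\C)C(=O)O[C@@H](CC=C(C)C)C#C | intermediate
18 | chlorobis(triphenylphosphine)[3,6-bis(methoxymethoxy)phthaloyl]cobalt, five-membered diacyl metallacycle of trivalent cobalt (formed in the flask) | COCOc1ccc(OCOC)c2C(=O)[Co-2](Cl)([P+](c3ccccc3)(c3ccccc3)c3ccccc3)([P+](c3ccccc3)(c3ccccc3)c3ccccc3)C(=O)c12 | intermediate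
19 | chloro(dimethylglyoxime)(pyridine)[3,6-bis(methoxymethoxy)phthaloyl]cobalt, octahedral complex of trivalent cobalt (formed in the flask) | COCOc1ccc(OCOC)c2C(=O)[Co-3]3(Cl)([n+]4ccccc4)([N+](O)=C(C)C(C)=[N+]3O)C(=O)c12 | intermediate
20 | (S)-1-[5,8-bis(methoxymethoxy)-1,4-dioxo-1,4-dihydronaphthalen-2-yl]-4-methylpent-3-enyl (E)-2-methylbut-2-enoate | C/C=C(\C)C(=O)O[C@@H](CC=C(C)C)C1=CC(=O)c2c(OCOC)ccc(OCOC)c2C1=O | intermediate
21 | (S)-1-(5,8-dihydroxy-1,4-dioxo-1,4-dihydronaphthalen-2-yl)-4-methylpent-3-enyl (E)-2-methylbut-2-enoate (O-tigloylalkannin) | C/C=C(\C)C(=O)O[C@@H](CC=C(C)C)C1=CC(=O)c2c(O)ccc(O)c2C1=O | target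

**Step count and risks**

Total step count: 9. Longest linear sequence: 6 steps (steps 4, 5, 6, 7, 8, 9); the dione branch (steps 1 to 3) joins at step 8.

Steps most likely to fail:

1. Step 8. What may go wrong: sluggish insertion of the branched alkyne into the electron-rich diacyl complex, competing oligomerisation of the alkyne, or attack of the liberated phosphine on the quinone as it forms. The last can be met by precipitating 19 and washing it free of PPh3 before the alkyne is added. The fallback is a Dötz benzannulation; it sets out from 2 and 17 and comes back to the route at 20. Bromine–lithium exchange on 2 (n-BuLi, THF, −78 °C) should give [2,5-bis(methoxymethoxy)phenyl]lithium F1, which adds to Cr(CO)6 to give lithium pentacarbonyl[2,5-bis(methoxymethoxy)benzoyl]chromate F2. O-Methylation with Me3OBF4 should give the methoxycarbene complex pentacarbonyl{[2,5-bis(methoxymethoxy)phenyl](methoxy)methylidene}chromium F3. Heating F3 with 17 (THF, 50 °C, then air) should give the naphthol (S)-1-[1-hydroxy-4-methoxy-5,8-bis(methoxymethoxy)naphthalen-2-yl]-4-methylpent-3-enyl (E)-2-methylbut-2-enoate F4. Oxidation with (NH4)2Ce(NO3)6 in aqueous MeCN at 0 °C should give 20; the sense of alkyne incorporation is again irrelevant once the symmetric quinone is formed.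

2. Step 3. What may go wrong: acidolysis of the MOM ethers by HBr formed during the radical bromination, electrophilic bromination of the electron-rich ring, or ring opening of the strained dione during hydrolysis. The fallback builds the dione with robust methyl ethers and exchanges them afterwards; it sets out from 1 and comes back to the route at 8.
   - O-Methylation of 1 (Me2SO4, K2CO3, acetone) gives 2-bromo-1,4-dimethoxybenzene F5.
   - NaNH2 and 3 in THF give, through 3,6-dimethoxybenzyne F6, the ketal 1,1,3,6-tetramethoxy-1,2-dihydrobenzocyclobutene F7, which aqueous HCl hydrolyses to 3,6-dimethoxybenzocyclobutenone F8.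
   - NBS/AIBN gives 2,2-dibromo-3,6-dimethoxybenzocyclobutenone F9, which warm aqueous H2SO4 hydrolyses to 3,6-dimethoxybenzocyclobutene-1,2-dione F10.
   - BBr3 (CH2Cl2, −78 → 0 °C), assisted by chelation to the neighbouring carbonyls, gives 3,6-dihydroxybenzocyclobutene-1,2-dione F11.
   - MOMCl/iPr2NEt converts F11 into 8.

3. Step 9. What may go wrong: incomplete cleavage of the second MOM ether, or ionisation at C1' with loss of tiglic acid under Lewis acid. The fallback deprotects first and acylates last; it sets out from 15 and comes back to the route at 21. Silylation of 15 (TBSCl, imidazole, DMF) gives (S)-tert-butyldimethyl[(6-methylhept-5-en-1-yn-3-yl)oxy]silane F12. Annulation of F12 with 8 under the conditions of step 8 (through 18 and 19) gives (S)-2-[1-(tert-butyldimethylsilyloxy)-4-methylpent-3-enyl]-5,8-bis(methoxymethoxy)-1,4-naphthoquinone F13. HCl in MeOH–THF (0 °C → rt) removes the silyl ether and both MOM ethers in one operation to give alkannin F14. Steglich acylation of F14 with 16 (DCC, DMAP, CH2Cl2) returns to 21; it should be selective for the side-chain hydroxyl because both phenols are hydrogen-bonded to the quinone carbonyls.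

**Further compounds**

F1 | step 8 | [2,5-bis(methoxymethoxy)phenyl]lithium | [Li]c1cc(OCOC)ccc1OCOC
F2 | step 8 | lithium pentacarbonyl[2,5-bis(methoxymethoxy)benzoyl]chromate | [Li+].[O-]C(c1cc(OCOC)ccc1OCOC)=[Cr](=C=O)(=C=O)(=C=O)(=C=O)=C=O
F3 | step 8 | pentacarbonyl{[2,5-bis(methoxymethoxy)phenyl](methoxy)methylidene}chromium | COC(c1cc(OCOC)ccc1OCOC)=[Cr](=C=O)(=C=O)(=C=O)(=C=O)=C=O
F4 | step 8 | (S)-1-[1-hydroxy-4-methoxy-5,8-bis(methoxymethoxy)naphthalen-2-yl]-4-methylpent-3-enyl (E)-2-methylbut-2-enoate | C/C=C(\C)C(=O)O[C@@H](CC=C(C)C)c1cc(OC)c2c(OCOC)ccc(OCOC)c2c1O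
F5 | step 3 | 2-bromo-1,4-dimethoxybenzene | COc1ccc(OC)c(Br)c1
F6 | step 3 | 3,6-dimethoxybenzyne | COC1=CC=C(OC)C#C1
F7 | step 3 | 1,1,3,6-tetramethoxy-1,2-dihydrobenzocyclobutene | COc1ccc(OC)c2c1CC2(OC)OC
F8 | step 3 | 3,6-dimethoxybenzocyclobutenone | COc1ccc(OC)c2c1CC2=O
F9 | step 3 | 2,2-dibromo-3,6-dimethoxybenzocyclobutenone | COc1ccc(OC)c2c1C(Br)(Br)C2=O
F10 | step 3 | 3,6-dimethoxybenzocyclobutene-1,2-dione | COc1ccc(OC)c2C(=O)C(=O)c12
F11 | step 3 | 3,6-dihydroxybenzocyclobutene-1,2-dione | Oc1ccc(O)c2C(=O)C(=O)c12
F12 | step 9 | (S)-tert-butyldimethyl[(6-methylhept-5-en-1-yn-3-yl)oxy]silane | CC(C)(C)[Si](C)(C)O[C@@H](CC=C(C)C)C#C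
F13 | step 9 | (S)-2-[1-(tert-butyldimethylsilyloxy)-4-methylpent-3-enyl]-5,8-bis(methoxymethoxy)-1,4-naphthoquinone | CC(C)(C)[Si](C)(C)O[C@@H](CC=C(C)C)C1=CC(=O)c2c(OCOC)ccc(OCOC)c2C1=O
F14 | step 9 | alkannin, (S)-5,8-dihydroxy-2-(1-hydroxy-4-methylpent-3-enyl)-1,4-naphthoquinone | O[C@@H](CC=C(C)C)C1=CC(=O)c2c(O)ccc(O)c2C1=O
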